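**Retrosynthetic overview**
1. Target 19 comes from α-hydroxy ketone 18 by chelation-controlled reduction (sets C1′); 18 comes from aryl bromide 16 and lithium alkoxide 6 of (S)-N,N-dimethyllactamide 5 (C2′ from the chiral pool).
2. The O-heterocycle (ring C) is the only ring made: acid cyclodehydration of benzylic alcohol 15 onto the unmasked phenol closes C2–O 2,3-trans. Rings A and B both come intact from catechol.
3. 15 comes from ring A Grignard 12 and (S)-2-arylpropanal 14. 14 arises by a stereospecific pinacol-type 1,2-aryl shift in the aluminium alkoxide of lactate-derived α-mesyloxy ketone 9: ring B moves from the carbinol carbon to the lactate carbon with inversion, which sets C3.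
4. 9 comes from ortho-lithiated, MOM-protected 4,6-dibromoguaiacol (from catechol) and the same lithium alkoxide 6, which is made once and used for both acylations.
5. Order: ring B functionalised, lactate unit attached, aryl shift with arylation, ring C closed, side chain built.

Assumption: (S)-2-hydroxy-N,N-dimethylpropanamide 5 is bought as the single enantiomer; the target is taken as drawn, 2,3-trans (2S,3S) with an erythro (1R,2S) diol.

**Route**

Step 1
Reactants: 1 catechol (benzene-1,2-diol)
Product: 2 2-methoxyphenol (guaiacol)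
Conditions: 1 (2 equiv), MeI (1 equiv), K2CO3 (1 equiv), acetone, 56 °C
Reagents that add atoms: iodomethane, CI
Why: Williamson ether synthesis; with catechol in excess and one equivalent of base mainly the mono-anion is alkylated, and water-soluble catechol and neutral veratrole are removed by extraction.

Step 2
Reactants: 2 2-methoxyphenol
Product: 3 2,4-dibromo-6-methoxyphenol
Conditions: Br2 (2.05 equiv), AcOH, 10 → 20 °C
Reagents that add atoms: bromine, BrBr
Why: Electrophilic aromatic bromination; the free hydroxyl is the strongest director, so the two bromines enter para and ortho to it.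

Step 3
Reactants: 3 2,4-dibromo-6-methoxyphenol
Product: 4 1,5-dibromo-3-methoxy-2-(methoxymethoxy)benzene
Conditions: MOMCl (1.5 equiv), i-Pr2NEt (2 equiv), CH2Cl2, 0 → 25 °C
Reagents that add atoms: chloromethyl methyl ether, COCCl
Why: O-alkylation of the phenol to its MOM acetal (protection); the acetal later steers the bromine–lithium exchange and is lost in the acidic ring closure.

Step 4
Reactants: 5 (S)-2-hydroxy-N,N-dimethylpropanamide
Product: 6 lithium (2S)-1-(dimethylamino)-1-oxopropan-2-olate (0.5 M stock solution in THF, kept under argon at −20 °C, made on a scale that serves steps 5 and 11)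
Conditions: n-BuLi (0.98 equiv, 2.5 M in hexanes), THF, −78 → 0 °C
Reagents that add atoms: n-butyllithium, [Li]CCCC
Why: Brønsted acid–base reaction (O-lithiation): at −78 °C the hydroxyl is deprotonated far faster than n-BuLi adds to the tertiary amide, butane leaves as the only by-product, and the stereocentre carries no acidic hydrogen in the alkoxide, so it is untouched.

Step 5
Reactants: 4 1,5-dibromo-3-methoxy-2-(methoxymethoxy)benzene; 6 lithium (2S)-1-(dimethylamino)-1-oxopropan-2-olate
Product: 8 (2S)-1-[5-bromo-3-methoxy-2-(methoxymethoxy)phenyl]-2-hydroxypropan-1-one, via aryllithium 7 (not isolated)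
Conditions: 4, n-BuLi (1.05 equiv), THF, −78 °C; then 6 (1.2 equiv, 0.5 M in THF), −78 → −20 °C; AcOH, −78 °C
Reagents that add atoms: none
Why: Bromine–lithium exchange is fastest at the bromide ortho to the chelating OMOM group, and acylation of the aryllithium by the O-lithiated tertiary amide stops at a chelated tetrahedral adduct that collapses to the ketone only on quench (amide acylation of an organolithium), so the lactate stereocentre is carried over unchanged.

Step 6
Reactants: 8 (2S)-1-[5-bromo-3-methoxy-2-(methoxymethoxy)phenyl]-2-hydroxypropan-1-one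
Product: 9 (2S)-1-[5-bromo-3-methoxy-2-(methoxymethoxy)phenyl]-1-oxopropan-2-yl methanesulfonate
Conditions: MsCl (1.3 equiv), Et3N (1.5 equiv), CH2Cl2, −20 °C
Reagents that add atoms: methanesulfonyl chloride, CS(=O)(=O)Cl
Why: O-sulfonylation (mesylation) does not touch the C–O bond of the stereocentre (retention), and the low temperature avoids enolisation of the α-sulfonyloxy ketone.

Step 7
Reactants: 1 catechol
Product: 10 1,2-dimethoxybenzene (veratrole)
Conditions: MeI (2.5 equiv), K2CO3 (3 equiv), acetone, 56 °C
Reagents that add atoms: iodomethane, CI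
Why: Exhaustive Williamson methylation of both phenols.

Step 8
Reactants: 10 1,2-dimethoxybenzene
Product: 11 4-bromo-1,2-dimethoxybenzene
Conditions: NBS (1.02 equiv), MeCN, 0 → 25 °C
Reagents that add atoms: N-bromosuccinimide, O=C1CCC(=O)N1Br
Why: Electrophilic aromatic bromination para to a methoxy group, the only unhindered activated position.

Step 9
Reactants: 9 (2S)-1-[5-bromo-3-methoxy-2-(methoxymethoxy)phenyl]-1-oxopropan-2-yl methanesulfonate; 11 4-bromo-1,2-dimethoxybenzene
Product: 15 (1R,2S)-2-[5-bromo-3-methoxy-2-(methoxymethoxy)phenyl]-1-(3,4-dimethoxyphenyl)propan-1-ol, via aryl Grignard reagent 12 (not isolated), via diisobutylaluminium alkoxide 13 (not isolated), via (S)-2-arylpropanal 14 (not isolated)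
Conditions: 9, i-Bu2AlH (1.05 equiv), CH2Cl2, −78 °C; Me2AlCl (1.5 equiv), −78 → −30 °C; then 12 (3 equiv; from 11, Mg, THF, 40 °C), −78 → −20 °C; H2O
Reagents that add atoms: none
Why: Proposed new method: i-Bu2AlH reduces the ketone to the aluminium β-mesyloxy alkoxide 13, Me2AlCl then pulls on the mesylate while the O–Al alkoxide pushes, so ring B (ipso carbon activated by its ortho oxygen) shifts from the carbinol carbon to the lactate carbon anti to the leaving group through a phenonium-like transition state (stereospecific pinacol-type 1,2-aryl shift, inversion), which turns the S-mesylate into aluminium-bound (S)-2-arylpropanal 14, forms the C3–aryl bond and sets C3; because the aluminium species left after the shift carry no Al–H and transfer alkyl or β-hydride only slowly below −30 °C, 14 should survive until aryl Grignard 12 (an arylalane after Mg-to-Al exchange) adds at −78 °C to form the C2–aryl bond, Felkin–Anh control giving mainly the 1R carbinol (both epimers converge in step 10); the closest known chemistry is the organoaluminium-promoted pinacol-type rearrangement of β-mesyloxy alcohols and its reductive variant (Suzuki–Tsuchihashi rearrangement), where the aldehyde is reduced as it forms and has not been trapped by a carbon nucleophile.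

Step 10
Reactants: 15 (1R,2S)-2-[5-bromo-3-methoxy-2-(methoxymethoxy)phenyl]-1-(3,4-dimethoxyphenyl)propan-1-ol
Product: 16 (2S,3S)-5-bromo-2-(3,4-dimethoxyphenyl)-7-methoxy-3-methyl-2,3-dihydro-1-benzofuran
Conditions: HCl (1.25 M in MeOH), 40 °C; concentrate; TFA (1.2 equiv), CH2Cl2, 0 °C
Reagents that add atoms: none
Why: Acid removes the MOM acetal and ionises the 3,4-dimethoxybenzylic alcohol, and 5-exo capture of the cation by the phenol (SN1 cyclodehydration) places the aryl group anti to the C3 methyl; reversible C2–O ionisation funnels any cis isomer to trans, so both carbinol epimers give the 2S centre under control of C3.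

Step 11
Reactants: 16 (2S,3S)-5-bromo-2-(3,4-dimethoxyphenyl)-7-methoxy-3-methyl-2,3-dihydro-1-benzofuran; 6 lithium (2S)-1-(dimethylamino)-1-oxopropan-2-olate
Product: 18 (2S)-1-[(2S,3S)-2-(3,4-dimethoxyphenyl)-7-methoxy-3-methyl-2,3-dihydro-1-benzofuran-5-yl]-2-hydroxypropan-1-one, via aryllithium 17 (not isolated)
Conditions: 16, n-BuLi (1.05 equiv), THF, −78 °C; then 6 (1.2 equiv, 0.5 M in THF), −78 → −20 °C; AcOH, −78 °C
Reagents that add atoms: none
Why: Bromine–lithium exchange followed by acylation with the O-lithiated amide as in step 5 (amide acylation of an organolithium); the benzylic ether has no group that reacts with n-BuLi at −78 °C, and the cold acetic acid quench keeps the α-hydroxy ketone from racemising.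

Step 12
Reactants: 18 (2S)-1-[(2S,3S)-2-(3,4-dimethoxyphenyl)-7-methoxy-3-methyl-2,3-dihydro-1-benzofuran-5-yl]-2-hydroxypropan-1-one
Product: 19 (1R,2S)-1-[(2S,3S)-2-(3,4-dimethoxyphenyl)-7-methoxy-3-methyl-2,3-dihydro-1-benzofuran-5-yl]propane-1,2-diol
Conditions: Zn(BH4)2 (1.0 equiv), Et2O, −30 → 0 °C; H2O
Reagents that add atoms: none
Why: Chelation-controlled (Cram-chelate) hydride reduction: zinc bridges the carbonyl and hydroxyl oxygens and hydride enters from the face of the small α-hydrogen, which gives the anti (erythro) 1R,2S diol.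

**Compound list**
1 | catechol (benzene-1,2-diol) | Oc1ccccc1O | starting material
2 | 2-methoxyphenol (guaiacol) | COc1ccccc1O | intermediate
3 | 2,4-dibromo-6-methoxyphenol | COc1cc(Br)cc(Br)c1O | intermediate
4 | 1,5-dibromo-3-methoxy-2-(methoxymethoxy)benzene | COCOc1c(Br)cc(Br)cc1OC | intermediate
5 | (S)-2-hydroxy-N,N-dimethylpropanamide | C[C@H](O)C(=O)N(C)C | starting material
6 | lithium (2S)-1-(dimethylamino)-1-oxopropan-2-olate | C[C@H]([O-])C(=O)N(C)C.[Li+] | intermediate
7 | [5-bromo-3-methoxy-2-(methoxymethoxy)phenyl]lithium | [Li]c1cc(Br)cc(OC)c1OCOC | intermediate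
8 | (2S)-1-[5-bromo-3-methoxy-2-(methoxymethoxy)phenyl]-2-hydroxypropan-1-one | C[C@H](O)C(=O)c1cc(Br)cc(OC)c1OCOC | intermediate
9 | (2S)-1-[5-bromo-3-methoxy-2-(methoxymethoxy)phenyl]-1-oxopropan-2-yl methanesulfonate | C[C@H](OS(C)(=O)=O)C(=O)c1cc(Br)cc(OC)c1OCOC | intermediate
10 | 1,2-dimethoxybenzene (veratrole) | COc1ccccc1OC | intermediate
11 | 4-bromo-1,2-dimethoxybenzene | COc1ccc(Br)cc1OC | intermediate
12 | (3,4-dimethoxyphenyl)magnesium bromide | COc1ccc([Mg]Br)cc1OC | intermediate
13 | diisobutylaluminium alkoxide of (2S)-1-[5-bromo-3-methoxy-2-(methoxymethoxy)phenyl]-2-(methylsulfonyloxy)propan-1-ol, both C1 epimers | CC(C)C[Al](CC(C)C)OC(c1cc(Br)cc(OC)c1OCOC)[C@H](C)OS(C)(=O)=O | intermediate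
14 | (2S)-2-[5-bromo-3-methoxy-2-(methoxymethoxy)phenyl]propanal | C[C@H](C=O)c1cc(Br)cc(OC)c1OCOC | intermediate
15 | (1R,2S)-2-[5-bromo-3-methoxy-2-(methoxymethoxy)phenyl]-1-(3,4-dimethoxyphenyl)propan-1-ol (major Felkin epimer; the 1S epimer is carried along) | C[C@H]([C@@H](O)c1ccc(OC)c(OC)c1)c1cc(Br)cc(OC)c1OCOC | intermediate
16 | (2S,3S)-5-bromo-2-(3,4-dimethoxyphenyl)-7-methoxy-3-methyl-2,3-dihydro-1-benzofuran | COc1ccc([C@H]2Oc3c(OC)cc(Br)cc3[C@@H]2C)cc1OC | intermediate
17 | [(2S,3S)-2-(3,4-dimethoxyphenyl)-7-methoxy-3-methyl-2,3-dihydro-1-benzofuran-5-yl]lithium | COc1ccc([C@H]2Oc3c(OC)cc([Li])cc3[C@@H]2C)cc1OC | intermediate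
18 | (2S)-1-[(2S,3S)-2-(3,4-dimethoxyphenyl)-7-methoxy-3-methyl-2,3-dihydro-1-benzofuran-5-yl]-2-hydroxypropan-1-one | COc1ccc([C@H]2Oc3c(OC)cc(C(=O)[C@H](C)O)cc3[C@@H]2C)cc1OC | intermediate
19 | (1R,2S)-1-[(2S,3S)-2-(3,4-dimethoxyphenyl)-7-methoxy-3-methyl-2,3-dihydro-1-benzofuran-5-yl]propane-1,2-diol | COc1ccc([C@H]2Oc3c(OC)cc([C@@H](O)[C@H](C)O)cc3[C@@H]2C)cc1OC | target

**Step count**
Total: 12 steps (step 4 is the one-off preparation of the lithium alkoxide solution used in steps 5 and 11). Longest linear sequence: 9 steps (steps 1, 2, 3, 5, 6, 9, 10, 11, 12 from catechol).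

**Steps most likely to fail**

Step 9 (the new step). Aldehyde 14 may be reduced or alkylated by the aluminium species before the Grignard arrives, or may enolise and lose ee. The MOM oxygen may also attack the mesylate carbon (O-5 participation) or be cleaved by Me2AlCl. The fallback uses known chemistry and sets out from 9. The established reductive form of the rearrangement (i-Bu2AlH 2.5 equiv, then Et3Al, CH2Cl2, −78 → 0 °C) reduces the aldehyde as it forms and gives the configurationally stable (2S)-2-[5-bromo-3-methoxy-2-(methoxymethoxy)phenyl]propan-1-ol F1. Buffered Dess–Martin oxidation at 0 °C then gives aldehyde 14, which is used at once with Grignard 12 at −78 °C. This comes back to the route at 15.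

Step 10. The benzylic cation can lose the C3 proton (E1 to the stilbene), which erodes ee, or can close to a cis/trans mixture. The fallback sets out from 15, taken as the chromatographically separated 1R epimer. The MOM group is removed without protic acid (TMSOTf, 2,2′-bipyridyl, CH2Cl2, 0 °C; then H2O) to give 4-bromo-2-[(1R,2S)-1-(3,4-dimethoxyphenyl)-1-hydroxypropan-2-yl]-6-methoxyphenol F2. The ring is then closed by Mitsunobu etherification (PPh3, DIAD, THF, 0 °C). This is an SN2 displacement with inversion, so the 1R carbinol becomes the 2S centre without a free cation. It comes back to the route at 16.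

Step 5. The aryllithium may be consumed by proton transfer, or may react sluggishly with the O-lithiated amide. The fallback sets out from 4. Amide 5 is silylated (TBSCl, imidazole, DMF) to (2S)-2-[tert-butyl(dimethyl)silyl]oxy-N,N-dimethylpropanamide F3. Aryllithium 7 (made from 4 as before) is acylated with F3 to give (2S)-1-[5-bromo-3-methoxy-2-(methoxymethoxy)phenyl]-2-[tert-butyl(dimethyl)silyl]oxypropan-1-one F4. Desilylation with HF·pyridine (THF, 0 °C) comes back to the route at 8.

**Further compounds**
F1 | step 9 | (2S)-2-[5-bromo-3-methoxy-2-(methoxymethoxy)phenyl]propan-1-ol | C[C@H](CO)c1cc(Br)cc(OC)c1OCOC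
F2 | step 10 | 4-bromo-2-[(1R,2S)-1-(3,4-dimethoxyphenyl)-1-hydroxypropan-2-yl]-6-methoxyphenol | C[C@H]([C@@H](O)c1ccc(OC)c(OC)c1)c1cc(Br)cc(OC)c1O
F3 | step 5 | (2S)-2-[tert-butyl(dimethyl)silyl]oxy-N,N-dimethylpropanamide | C[C@H](O[Si](C)(C)C(C)(C)C)C(=O)N(C)C
F4 | step 5 | (2S)-1-[5-bromo-3-methoxy-2-(methoxymethoxy)phenyl]-2-[tert-butyl(dimethyl)silyl]oxypropan-1-one | C[C@H](O[Si](C)(C)C(C)(C)C)C(=O)c1cc(Br)cc(OC)c1OCOC
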